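A direct plan would join a silyl-capped C4 ynone enolate and a C4 acid chloride by Claisen acylation to 1-(trimethylsilyl)oct-1-yne-3,5-dione A1,
would then close the ring in one flask by NBS bromination, bromodesilylation and AgNO3-catalysed 6-endo-dig attack of the enol oxygen on the bromoalkyne to 2,3,5-tribromo-6-propyl-4H-pyran-4-one A2,
and would end with a radical double bromination of the propyl CH2 next to the ring.
Its weakest step would be the brominative oxacyclisation: an O1–C2 closure onto a haloalkyne has no precedent, and the 6-endo against 5-exo choice and three separate brominations would be left to one flask.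
The second would be the closing Wohl–Ziegler bromination: it would have to stop at exactly two bromines on one carbon of the most advanced material, against further chain bromination, HBr loss to a bromopropenyl group and photolysis of ring C–Br bonds.
The third would be the acylation, which would spend a second equivalent of the ynone enolate as base and risk O-acylation.

**Plan of the new route** (pyranone numbering: O1, C2(Br), C3(Br), C4(=O), C5(Br), C6(CBr2Et))
The retrosynthesis takes out C3 with its bromine as dibromocarbene, cutting C2–C3 and C3–C4; this leaves a 3-silyloxyfuran whose oxygen and four carbons are O1, C2, C4, C5 and C6.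
This is possible because O1–C2(Br)=C3(Br)–C4(=O) is exactly what a CBr insertion into the doubly oxygen-substituted C2=C3 enol-ether bond of a 3-oxygenated furan leaves, and the 4-silyloxypyrylium formed on the way is aromatic.
The furan-3(2H)-one is cut at O1–C2 (enolate O-alkylation by a CHBr2 ketone) and at C5–C6 (acylation of 2-methoxypropene by 2,2-dibromobutanoyl bromide).
Ring order: the five-membered furanone first, the six-membered ring last, by one-carbon ring expansion and not by cyclisation.
The CBr2Et group enters ready-made by ionic α-bromination of an acyl bromide, the C2 and C5 bromines by ionic bromination of the open chain, and C3–Br with the inserted carbon; so neither a closure onto a haloalkyne nor a late radical bromination occurs.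

Key step: step 5

Remark: 8 is drawn as its keto tautomer; the 3-hydroxyfuran tautomer would be silylated to the same 10.

**Step 1**
Reactants: 1 2-bromobutanoyl bromide
Product: 2 2,2-dibromobutanoyl bromide
Conditions: Br2 (1.3 equiv), PBr3 (cat.), neat, 90–100 °C, 16 h, HBr swept out with N2; distil
Reagents that add atoms: bromine, BrBr
Why: A second Hell–Volhard–Zelinsky bromination through the acyl bromide enol, which has only one enolisable carbon, should turn the racemic CHBr centre into the achiral CBr2 group by ionic chemistry on a commercial C4 acid halide.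

**Step 2**
Reactants: 2 2,2-dibromobutanoyl bromide; 3 2-methoxypropene
Product: 4 (E)-5,5-dibromo-2-methoxyhept-2-en-4-one
Conditions: 3 (2.0 equiv), pyridine (1.2 equiv), CH2Cl2, −10 → 20 °C, 12 h
Reagents that add atoms: none
Why: Acylation of an enol ether by an α,α-dihaloacyl halide (the β-alkoxyvinyl ketone synthesis known with trichloroacetyl and dichloroacetyl chloride) should form the C5–C6 bond without any enolate, since pyridine only removes HBr from the oxocarbenium adduct and 2 has no α-hydrogen for a ketene path; the E isomer with acyl and methoxy anti is the usual product.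

**Step 3**
Reactants: 4 (E)-5,5-dibromo-2-methoxyhept-2-en-4-one
Product: 5 (E)-1,1,5,5-tetrabromo-2-methoxyhept-2-en-4-one
Conditions: Br2 (2.1 equiv), CH2Cl2, 0 °C; then pyridine (2.2 equiv), 0 → 20 °C
Reagents that add atoms: bromine, BrBr
Why: Regiospecific allylic mono- and dibromination of 4-methoxyalk-3-en-2-ones that carry a non-enolisable polyhaloalkyl ketone is a known reaction with Br2 and pyridine (bromine adds to the enol ether, pyridine removes a methyl proton, the allylic bromide returns to conjugation), and the CBr2Et side has no α-hydrogen to compete; the alkene geometry is of no consequence because step 4 hydrolyses the enol ether.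

**Step 4**
Reactants: 5 (E)-1,1,5,5-tetrabromo-2-methoxyhept-2-en-4-one
Product: 8 2,4-dibromo-5-(1,1-dibromopropyl)furan-3(2H)-one, via tetrabromo diketone 6 (not isolated), via pentabromo diketone 7 (not isolated)
Conditions: 1 M H2SO4, MeCN, 20 °C; NBS (1.0 equiv), 0 °C; extract into CH2Cl2, dry, evaporate; K2CO3 (1.1 equiv), acetone, 0 → 20 °C; filter, short silica plug
Reagents that add atoms: water, O; N-bromosuccinimide (NBS), O=C1CCC(=O)N1Br
Why: Acid hydrolysis of the vinylogous ester should free the enolised 1,3-diketone 6, NBS should brominate its only doubly activated carbon to 7, and the enolate formed with K2CO3 should close the furanone by 5-exo-tet O-alkylation at the secondary CHBr2 carbon (the tertiary CBr2Et carbon cannot undergo SN2), the standard route from 1-halo-2,4-diones to furan-3(2H)-ones; the C2 centre of 8 is racemic and is erased in step 5.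

**Step 5**
Reactants: 8 2,4-dibromo-5-(1,1-dibromopropyl)furan-3(2H)-one; 9 bromoform
Product: 13 2,3,5-tribromo-6-(1,1-dibromopropyl)-4H-pyran-4-one (target), via silyloxyfuran 10 (not isolated), via dibromocyclopropane 11 (not isolated), via silyloxypyrylium bromide 12 (not isolated)
Conditions: TBSOTf (1.1 equiv), iPr2NEt (1.2 equiv), CH2Cl2, −78 → 0 °C; solvent swap to hexane, filter under Ar; 9 (4 equiv), KOtBu (2.0 equiv, in portions), hexane, −40 → 0 °C, dark; then 20 °C, 1 h
Reagents that add atoms: tert-butyldimethylsilyl trifluoromethanesulfonate (TBSOTf), CC(C)(C)[Si](C)(C)OS(=O)(=O)C(F)(F)F (its silyl group is carried only by 10–12; none of its atoms remain in 13)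
Why: Proposed new method: one-carbon ring expansion of a 3-silyloxyfuran by dibromocarbene. Enolisation and O-silylation of 8 should give the aromatic silyl enol ether 10, and CBr2 (from CHBr3 and KOtBu, with bromoform in excess so that no free alkoxide meets the CBr2Et group or the product) should add as an electrophile by [2+1] cycloaddition to the C2=C3 bond to give the 2-oxabicyclo[3.1.0]hexene 11. Loss of one bromide from the CBr2 carbon with disrotatory opening of the cyclopropyl cation, pushed by the ring oxygen and the OSi group, cleaves the old C2–C3 bond and gives the aromatic 4-silyloxypyrylium bromide 12, which bromide desilylates to 13 and TBSBr; the six-membered ring thus arises by electrocyclic opening of the three-membered ring, not by a cyclisation. The closest known reaction types are the dihalocarbene ring expansion of cyclic silyl enol ethers and alkyl enol ethers to 2-halo-enones and the Ciamician–Dennstedt conversion of pyrroles and indoles into 3-halopyridines and 3-haloquinolines; neither has been shown on a 3-oxygenated furan or on a bromine-bearing enol-ether carbon. The step needs site selectivity for C2=C3 over C4=C5, which is secured by two oxygen donors on C2=C3 against one on C4=C5, the latter also carrying the bulky, electron-poor CBr2Et group. The racemic C2 centre of 8 and the two bridgeheads of 11 vanish, so 13 is achiral.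

**Compound list**
1 | 2-bromobutanoyl bromide (racemic) | CCC(Br)C(=O)Br | starting material
2 | 2,2-dibromobutanoyl bromide | CCC(Br)(Br)C(=O)Br | intermediate
3 | 2-methoxypropene | COC(C)=C | starting material
4 | (E)-5,5-dibromo-2-methoxyhept-2-en-4-one | CCC(Br)(Br)C(=O)/C=C(\C)OC | intermediate
5 | (E)-1,1,5,5-tetrabromo-2-methoxyhept-2-en-4-one | CCC(Br)(Br)C(=O)/C=C(\C(Br)Br)OC | intermediate
6 | 1,1,5,5-tetrabromoheptane-2,4-dione (enolised, drawn as diketone) | CCC(Br)(Br)C(=O)CC(=O)C(Br)Br | intermediate
7 | 1,1,3,5,5-pentabromoheptane-2,4-dione (racemic, enolisable C3) | CCC(Br)(Br)C(=O)C(Br)C(=O)C(Br)Br | intermediate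
8 | 2,4-dibromo-5-(1,1-dibromopropyl)furan-3(2H)-one (racemic) | CCC(Br)(Br)C1=C(Br)C(=O)C(Br)O1 | intermediate
9 | bromoform | BrC(Br)Br | starting material
10 | tert-butyl{[2,4-dibromo-5-(1,1-dibromopropyl)furan-3-yl]oxy}dimethylsilane | CCC(Br)(Br)c1oc(Br)c(O[Si](C)(C)C(C)(C)C)c1Br | intermediate
11 | 1,4,6,6-tetrabromo-5-[(tert-butyldimethylsilyl)oxy]-3-(1,1-dibromopropyl)-2-oxabicyclo[3.1.0]hex-3-ene (racemic) | CCC(Br)(Br)C1=C(Br)C2(O[Si](C)(C)C(C)(C)C)C(Br)(Br)C2(Br)O1 | intermediate
12 | 2,3,5-tribromo-4-[(tert-butyldimethylsilyl)oxy]-6-(1,1-dibromopropyl)pyrylium bromide | CCC(Br)(Br)c1[o+]c(Br)c(Br)c(O[Si](C)(C)C(C)(C)C)c1Br.[Br-] | intermediate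
13 | 2,3,5-tribromo-6-(1,1-dibromopropyl)-4H-pyran-4-one (achiral) | CCC(Br)(Br)c1oc(Br)c(Br)c(=O)c1Br | target

Total step count: 5. Longest linear sequence: 5 steps (1 → 2 → 4 → 5 → 8 → 13).

**Steps most likely to fail**

Step 5. The carbene may fail to add to the crowded, bromine-bearing C2=C3 bond of 10, or alkoxide may strip HBr from the CBr2Et group or cleave the silyl ether before cyclopropanation. The fallback uses known chemistry, sets out from 2 and returns at 13. Acetyl bromide and 1,1-dibromoethene with AlBr3 in CH2Cl2 would give 4,4,4-tribromobutan-2-one F1, which loses HBr with Et3N to 4,4-dibromobut-3-en-2-one F2 (the bromine counterpart of the classical β,β-dichlorovinyl ketone synthesis). Soft-enolisation Claisen acylation of F2 with 2 (MgBr2·OEt2, iPr2NEt, CH2Cl2, 0 °C) would give 1,1,6,6-tetrabromooct-1-ene-3,5-dione F3. Its enol oxygen would displace one vinylic bromide by addition–elimination (K2CO3, acetone) to give 2-bromo-6-(1,1-dibromopropyl)-4H-pyran-4-one F4. Electrophilic bromination of F4 at C3 and C5 (Br2, NaOAc, AcOH, 50 °C) would then give 13.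

Step 4. The labile C2 bromine of 8 may be lost by hydrolysis, base may cleave the CHBr2 ketone, or bromine may be transferred from C3 of 7 between molecules. The fallback sets out from 5 and returns at 13. Heating 5 in MeCN at 70 °C with 2,6-di-tert-butylpyridine would close the ring through the neutral carbonyl oxygen (as in the tetronate synthesis from 4-bromo-3-methoxycrotonates) and keep the methyl enol ether, giving 2-bromo-5-(1,1-dibromopropyl)-3-methoxyfuran F5. NBS in MeCN at −20 °C would brominate its only free ring position to 2,4-dibromo-5-(1,1-dibromopropyl)-3-methoxyfuran F6. F6 would take the place of 10 under the carbene conditions of step 5 (CHBr3, KOtBu), and the resulting 2,3,5-tribromo-6-(1,1-dibromopropyl)-4-methoxypyrylium bromide F7 would lose bromomethane to give 13.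

Step 3. Bromination may occur at the vinylic C3–H instead of the methyl group, or stop unevenly and give a mixture of mono-, di- and tribromides. The fallback sets out from 2 and returns at 8. Friedel–Crafts acylation of 3-bromo-1-(trimethylsilyl)prop-1-yne with 2 (AlBr3, CH2Cl2, −20 °C) would give 1,5,5-tribromohept-2-yn-4-one F8, so that the carbon that will carry the ring oxygen arrives already functionalised. Acid-catalysed hydration (TfOH cat., aqueous dioxane) would give 1,5,5-tribromoheptane-2,4-dione F9, which K2CO3 in acetone would close to 5-(1,1-dibromopropyl)furan-3(2H)-one F10. NBS would brominate C4 to give 4-bromo-5-(1,1-dibromopropyl)furan-3(2H)-one F11. Silylation (TBSOTf, iPr2NEt) to {[4-bromo-5-(1,1-dibromopropyl)furan-3-yl]oxy}(tert-butyl)dimethylsilane F12, followed by NBS at −78 °C, would place the last bromine at C2 and give 8.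

**Further compounds**
F1 | step 5 | 4,4,4-tribromobutan-2-one | CC(=O)CC(Br)(Br)Br
F2 | step 5 | 4,4-dibromobut-3-en-2-one | CC(=O)C=C(Br)Br
F3 | step 5 | 1,1,6,6-tetrabromooct-1-ene-3,5-dione | CCC(Br)(Br)C(=O)CC(=O)C=C(Br)Br
F4 | step 5 | 2-bromo-6-(1,1-dibromopropyl)-4H-pyran-4-one | CCC(Br)(Br)c1cc(=O)cc(Br)o1
F5 | step 4 | 2-bromo-5-(1,1-dibromopropyl)-3-methoxyfuran | CCC(Br)(Br)c1cc(OC)c(Br)o1
F6 | step 4 | 2,4-dibromo-5-(1,1-dibromopropyl)-3-methoxyfuran | CCC(Br)(Br)c1oc(Br)c(OC)c1Br
F7 | step 4 | 2,3,5-tribromo-6-(1,1-dibromopropyl)-4-methoxypyrylium bromide | CCC(Br)(Br)c1[o+]c(Br)c(Br)c(OC)c1Br.[Br-]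
F8 | step 3 | 1,5,5-tribromohept-2-yn-4-one | BrCC#CC(=O)C(Br)(Br)CC
F9 | step 3 | 1,5,5-tribromoheptane-2,4-dione | BrCC(=O)CC(=O)C(Br)(Br)CC
F10 | step 3 | 5-(1,1-dibromopropyl)furan-3(2H)-one | CCC(Br)(Br)C1=CC(=O)CO1
F11 | step 3 | 4-bromo-5-(1,1-dibromopropyl)furan-3(2H)-one | CCC(Br)(Br)C1=C(Br)C(=O)CO1
F12 | step 3 | {[4-bromo-5-(1,1-dibromopropyl)furan-3-yl]oxy}(tert-butyl)dimethylsilane | CCC(Br)(Br)c1occ(O[Si](C)(C)C(C)(C)C)c1Br
A1 | direct plan | 1-(trimethylsilyl)oct-1-yne-3,5-dione | CCCC(=O)CC(=O)C#C[Si](C)(C)C
A2 | direct plan | 2,3,5-tribromo-6-propyl-4H-pyran-4-one | CCCc1oc(Br)c(Br)c(=O)c1Br
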